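## Analysis of the target

The target is a (2R,3S)-flavan-3-ol of the afzelechin type, made of ring A (the phloroglucinol-type benzene ring C4a–C8a), ring C (the pyran with C2 and C3) and ring B (the 4-hydroxyphenyl group on C2, whose oxygen is called O(B) here because primed numbers are kept for the oxolanes). Both free carbons of ring A, C6 and C8, carry the same arm: a diarylmethine carbon Ca (bonded to ring A, to a 4-hydroxyphenyl group and to C3') followed by a fully substituted oxolane made of O1', C2' with a 2,4-dihydroxyphenyl group, C3' bonded to Ca, C4' with a 2,4-dihydroxybenzoyl group and C5' with a 4-hydroxyphenyl group. There are twelve stereocentres: C2 (R) and C3 (S) of the flavan and, identically in both arms, Ca (S), C2' (R), C3' (S), C4' (S) and C5' (S). In each oxolane the C2' aryl group, the C3' substituent and the C5' aryl group lie on one face and the aroyl group on the other (2',3'-cis, 3',4'-trans, 4',5'-trans). The sensitive groups are sixteen hydroxyl groups (fifteen of them phenols), three kinds of electron-rich benzylic C–O bonds (C2–O1, C2'–O1', C5'–O1') that ionise with acid, and the C4'–H bond next to an aryl ketone. The difficulty is that five stereocentres must be built twice, with the same absolute sense, on two crowded neighbouring positions of one benzene ring, and that the two Ca centres are too far from C2 and C3 for the chiral pool to control them. The strategy rests on one feature: Ca on C6 is ortho to O5, Ca on C8 is ortho to O7, and each Ca is two bonds from C2', so an acyl bond from O5 (or O7) to C2' closes the six-membered ring O–C2'(=O)–C3'–Ca–C(ring A)–C(ring A), a 3,4-dihydrocoumarin whose position 4 is Ca, position 3 is C3' and carbonyl carbon is C2'. Ring A can carry two such pyranone rings at once, and in their unsaturated form both Ca atoms are flat β-carbons of enoates.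

## Retrosynthetic reasoning

29 from 28. All sixteen hydroxyl groups are carried as benzyl ethers, so the last step is a single hydrogenolysis that makes no skeletal bond and touches no stereocentre.

28 from 27. The C2'–H bond of each oxolane is cut, which leads back to the cyclic hemiketal 27. C2' is the one ring carbon whose aryl group is cis to the substituent of its neighbour. That arrangement results when a small nucleophile (hydride) adds to a planar oxocarbenium carbon from the face away from the C3' and C5' groups. The reverse order, an aryl nucleophile adding to an oxocarbenium carbon that bears hydrogen, would place the aryl group trans, so C2' has to arrive at the ketone oxidation level with its aryl group already attached.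

27 from 23 and 24. Opening the hemiketal (O1'–C2') gives the hydroxy diketone 26, and the C4'–C5' bond is then cut as an aldol bond in each arm, which releases one molecule of 24 per arm, two in all. C4' is α to the aroyl carbonyl and C5' is an aryl carbinol, so this is the natural retron. The forward reaction has to enolise only the ketone that has an α-methylene group, fix the enolate geometry (25) so that C4' and C5' come out syn, and let C3' decide the face. Ring closure then needs no reagent.

23 from 19 and 22. The four aryl–carbonyl bonds are cut together. All four ketones carry the same 2,4-dioxygenated aryl group, so one aryllithium (22, from 21, from 20) can make them all, four molecules of 22 per molecule of 19. This works if each carbonyl group is present as its N-methoxy-N-methylamide, which accepts exactly one aryl group.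

19 from 18 from 17. The two amide groups that sit at C2' are traced back to the lactone acyl bonds O5–C2' and O7–C2'. Going back into the ring is worthwhile because in the ring C3' is held rigidly next to Ca, which is not true of any open-chain relative.

17 from 15. The C3'–C4' bond is cut as a lactone enolate alkylation (via 16). In the 4-aryl-3,4-dihydrocoumarin the aryl group on Ca shields one face, so C3' is set trans to it by the ring and not by an acyclic model.

15 from 13 and 14 (the key disconnection). The bond from Ca to its 4-oxyphenyl group is cut in both arms, which releases two molecules of 14. Of the three bonds at Ca, this is the best choice. The bond to ring A would demand two Friedel–Crafts-type alkylations of a crowded arene by hindered electrophiles, and the bond to C3' would leave Ca to acyclic control. The bond to the aryl group can be formed by conjugate addition to a flat, rigid pyranone under control of a chiral catalyst, which gives both Ca centres the same sense regardless of C2 and C3. The forward reaction must add twice, in 1,4-fashion, without opening the lactones.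

13 from 11, 10 and 9. The second pyranone ring (O5–C2' and the C6–Ca double bond) is removed by retro-olefination and retro-lactonisation to the ortho-hydroxy aldehyde 11, and from there to 9, which still has hydrogen at C6.

9 from 7, 6, 4, 3 and 1. The first pyranone ring is removed the same way. The order is dictated by a pairing problem: a side chain on C6 could lactonise onto O5 or O7, whereas a side chain on C8 can reach only O7. Building both rings in one operation from formyl groups at C6 and C8 would therefore give mixtures. The C8/O7 ring is built first, while O5 is still benzylated, and the C6/O5 ring second, when O5 is the only hydroxyl left. Selective benzylation of only O3 and O(B) of 1 is not realistic, so 1 is perbenzylated (3, via 2) and each ring A hydroxyl is uncovered only when an ortho aldehyde can direct the cleavage. C8 is addressed first through its known preference in bromination (4, 5, 6).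

## Alternatives that were turned down

Alternative 1: The C3'–C4' bond of both arms is disconnected. In the forward direction the two enol oxygen atoms that flank C3' and C4' are tied through a diisopropylsilyl group in each arm. Oxidation at a carbon anode (LiClO4, 2,6-lutidine, acetonitrile) removes an electron from each tethered unit, C3' and C4' join through a transient seven-membered ring, and a second oxidation with loss of silicon gives the bis(1,4-diketone) A1. In its favour, the most hindered C–C bond of each arm is made intramolecularly and without strong base, and the tether can relay the C3'/C4' relationship. A1 is also the bis-silyl ether of 26, so this plan would join the present route at 27. Against it for this target, the substrate carries more than a dozen alkoxyarene rings, including the trialkoxy ring A, whose oxidation potentials lie close to that of a silyl enol ether, so arene oxidation competes at the electrode twice in one molecule. Ca and C5' must already be in place in open-chain form, so the hardest question (both Ca centres with one sense) is only moved upstream. Mixed silyl-bridged enol ether units of defined geometry also have to be made twice on a crowded arene. Alternative 1 is stronger on the C3'–C4' bond itself; the chosen route gives up that convergence for a catalytic, precedented step that sets Ca and for bond formations with no redox ambiguity.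

Alternative 2: Here the ring A–Ca bonds and the ring A–oxygen bonds at C7 and C5 are disconnected together with Ca–C3' and O–C2'. CsF unmasks an aryne bond at C7–C8 and then at C5–C6 of ring A. Each aryne bond adds across a formyl C=O group that supplies Ca (C7–O and C8–Ca, then C5–O and C6–Ca), and the adduct opens to an ortho-quinone methide unit. This unit adds to an enol ether double bond C2'=C3' held in a preformed five-membered ring (hetero-Diels–Alder reaction, forming Ca–C3' and O–C2'), which closes two six-membered ketal rings and gives the bis-ketal A2 with the whole carbon skeleton. On step count and convergence it is clearly the strongest of all the plans. Against it, ring A would have to be prepared without O5 and O7 and with two aryne-generating group pairs, so the chiral-pool flavan cannot be used as it is. Each aryne insertion has a regiochemical choice. Each cycloaddition creates Ca, C3' and C2' with only endo/exo and facial bias from the five-membered partner and none from the flavan, so the two arms are not tied to one absolute sense. A2 must then be reduced at C2' with selective cleavage of the aryl–oxygen ketal bond. The chosen route is longer, but every bond comes from a reaction with a close precedent and Ca is fixed by a catalyst.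

Alternative 3: The C4'–C5' bond is disconnected. In the forward direction each arm holds C5' as the acetal carbon of a seven-membered ring in which it is bonded to an enol oxygen. Me2AlCl cleaves the bond between C5' and that oxygen, and the carbon C4' of the resulting dimethylaluminium enolate closes on the oxocarbenium carbon C5' (an oxygen-to-carbon 1,3-shift with ring contraction). This gives A3, which is the same compound as 28. On the endgame it is stronger than the chosen route: one intramolecular step makes the oxolane and the C4'/C5' relationship with no reliance on an open-chain facial bias. Against it, the seven-membered rings must already hold Ca, C2' and C3' in the right configuration and have to be assembled twice on ring A. The 2,4-dialkoxyphenyl-substituted C2'–O bond ionises under the same Lewis acid as the C5'–O bond, which puts the cis C2' centre at risk. The chosen route instead sets C2' last, at low temperature, and solves the Ca problem first.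

Key step: step 9

Assumption: (+)-afzelechin 1 is bought as the single (2R,3S) enantiomer, so C2 and C3 come from the chiral pool and are never part of a reacting centre.

## Route

Step 1
Reactants: 1 (+)-afzelechin
Product: 3 3,5,7,O(B)-tetra-O-benzylafzelechin, via 5,7,O(B)-tri-O-benzylafzelechin 2 (not isolated)
Conditions: BnBr, K2CO3, DMF, rt; then NaH, 0 °C to rt
Reagents that add atoms: benzyl bromide, BrCc1ccccc1
Why: Williamson etherification; carbonate benzylates the three phenols to 2, then NaH deprotonates the secondary 3-OH for the fourth benzylation, and C2 and C3 are not involved.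

Step 2
Reactants: 3 3,5,7,O(B)-tetra-O-benzylafzelechin
Product: 4 8-bromo-3,5,7,O(B)-tetra-O-benzylafzelechin
Conditions: NBS, CH2Cl2, −78 to 0 °C
Reagents that add atoms: N-bromosuccinimide, O=C1CCC(=O)N1Br
Why: Electrophilic aromatic bromination; in 5,7-dialkoxyflavans C8 is the more reactive ring A position, a selectivity established for benzylated flavan-3-ols, and one equivalent at low temperature leaves C6 and ring B untouched.

Step 3
Reactants: 4 8-bromo-3,5,7,O(B)-tetra-O-benzylafzelechin
Product: 6 3,5,7,O(B)-tetra-O-benzylafzelechin-8-carbaldehyde, via 8-lithio flavan 5 (not isolated)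
Conditions: n-BuLi, THF, −78 °C; DMF, −78 to 0 °C; AcOH
Reagents that add atoms: N,N-dimethylformamide, CN(C)C=O
Why: Bromine–lithium exchange is faster than any deprotonation at −78 °C, and the aryllithium 5 is formylated by DMF (Bouveault-type formylation).

Step 4
Reactants: 6 3,5,7,O(B)-tetra-O-benzylafzelechin-8-carbaldehyde
Product: 7 3,5,O(B)-tri-O-benzyl-7-hydroxyafzelechin-8-carbaldehyde
Conditions: MgBr2·OEt2, toluene/Et2O, 80 °C; aq. HCl
Reagents that add atoms: none
Why: Chelation-controlled debenzylation; magnesium bridges the aldehyde oxygen and O7 and bromide removes that benzyl group, while the other benzyl ethers have no ortho carbonyl and the second ortho neighbour of the aldehyde is the ring oxygen O1.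

Step 5
Reactants: 7 3,5,O(B)-tri-O-benzyl-7-hydroxyafzelechin-8-carbaldehyde
Product: 9 mono-coumarin (3,5,O(B)-tri-O-benzylafzelechin bridged O7–C(=O)–CH=CH–C8), via (E)-cinnamate ester 8 (not isolated)
Conditions: Ph3P=CHCO2Et, PhNEt2, reflux
Reagents that add atoms: ethyl (triphenylphosphoranylidene)acetate, CCOC(=O)C=P(c1ccccc1)(c1ccccc1)c1ccccc1
Why: Wittig olefination gives 8, which at reflux isomerises about the double bond and lactonises (classical coumarin synthesis from salicylaldehydes); O7 is the only free hydroxyl, so the ring can close only between O7 and C8.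

Step 6
Reactants: 9 mono-coumarin
Product: 10 6-formyl mono-coumarin (9 with CHO at C6)
Conditions: Cl2CHOMe, TiCl4, CH2Cl2, −78 to −20 °C; H2O
Reagents that add atoms: dichloromethyl methyl ether, COC(Cl)Cl; water, O
Why: Rieche formylation; C6 is the only unsubstituted carbon of ring A and is activated by O5 (ortho), O7 (ortho) and O1 (para), whereas ring B has a single alkoxy group and the pyranone double bond is electron-poor.

Step 7
Reactants: 10 6-formyl mono-coumarin
Product: 11 6-formyl-5-hydroxy mono-coumarin (10 without the benzyl group on O5)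
Conditions: MgBr2·OEt2, toluene/Et2O, 80 °C; aq. HCl
Reagents that add atoms: none
Why: The same chelation-controlled debenzylation as in step 4; O5 is now the only benzyl ether ortho to a carbonyl group, because O7 is part of the lactone.

Step 8
Reactants: 11 6-formyl-5-hydroxy mono-coumarin
Product: 13 afzelechin-fused bis-coumarin (O5–C(=O)–CH=CH–C6 and O7–C(=O)–CH=CH–C8; 3-O-benzyl and O(B)-benzyl; 2R,3S), via (E)-cinnamate ester 12 (not isolated)
Conditions: Ph3P=CHCO2Et, PhNEt2, reflux
Reagents that add atoms: ethyl (triphenylphosphoranylidene)acetate, CCOC(=O)C=P(c1ccccc1)(c1ccccc1)c1ccccc1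
Why: Wittig olefination and thermal lactonisation as in step 5; O5 is the only hydroxyl left, so the order of events enforces the pairing O7/C8 and O5/C6.

Step 9
Reactants: 13 afzelechin-fused bis-coumarin; 14 4-(benzyloxy)phenylboronic acid
Product: 15 bis(4-aryl-3,4-dihydrocoumarin) (13 with a 4-(benzyloxy)phenyl group on each Ca and H on each C3'; both Ca (S))
Conditions: Rh(acac)(C2H4)2 (6 mol%), (S)-SEGPHOS (6.6 mol%), 14 (8 equiv), 1,4-dioxane/H2O 10:1, 60 °C
Reagents that add atoms: 4-(benzyloxy)phenylboronic acid (compound 14), OB(O)c1ccc(OCc2ccccc2)cc1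
Why: Hayashi–Miyaura asymmetric 1,4-addition, the closest known case being the rhodium–bisphosphine-catalysed addition of arylboronic acids to coumarins that gives 4-aryl-3,4-dihydrocoumarins; here it has to run at two pyranone rings fused to one benzene ring, so two molecules of 14 are taken up, one per ring. Transmetalation from 14 to the hydroxo complex of monovalent rhodium gives an aryl–rhodium species, the C3'=Ca double bond inserts into the Rh–aryl bond with the aryl group going to Ca, and water protonates the resulting oxa-π-allyl rhodium enolate at C3' and returns the hydroxo complex. No ring is closed; two C–C bonds and two stereocentres are formed. Each Ca is controlled by the ligand alone: the flat, rigid pyranone can bind in the C2-symmetric pocket by only one enantioface, and (S)-SEGPHOS is the enantiomer expected, by analogy with simple coumarins, to give (S) at both centres, while C2 and C3 of the flavan are too remote to interfere. The step needs 1,4- rather than 1,2-addition (secured by the soft aryl–rhodium species and the ester-type carbonyl), intact lactones (neutral aqueous dioxane) and complete double addition, for which 14 is used in excess because protodeboronation competes and each β-carbon has an oxygen-bearing peri neighbour. The two additions should be independent, since the β-carbons are separated by ring A and the first aryl group takes a pseudoaxial position away from the second reaction site.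

Step 10
Reactants: 15 bis(4-aryl-3,4-dihydrocoumarin)
Product: 17 bis(3,4-trans-3-(2-methoxy-2-oxoethyl)-4-aryl-3,4-dihydrocoumarin), via bis(lithium enolate) 16 (not isolated)
Conditions: LiN(SiMe3)2, THF, −78 °C; BrCH2CO2Me, −78 to −40 °C
Reagents that add atoms: methyl bromoacetate, COC(=O)CBr
Why: Lactone enolate alkylation (SN2); the aryl group on Ca is pushed pseudoaxial by the peri oxygen and shields one face of each enolate, so the electrophile enters anti to it and C3' is set trans to Ca in both rings, which forms the C3'–C4' bonds.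

Step 11
Reactants: 17 bis(3,4-trans-3-(2-methoxy-2-oxoethyl)-4-aryl-3,4-dihydrocoumarin)
Product: 18 tetrakis(N-methoxy-N-methylamide) 5,7-diol (both lactones opened; each arm Ca(aryl)–C3'H(C(=O)N(OMe)Me)–C4'H2–C(=O)N(OMe)Me)
Conditions: AlMe3, MeNH(OMe)·HCl, CH2Cl2, 0 °C to rt; aq. HCl
Reagents that add atoms: N,O-dimethylhydroxylamine hydrochloride, CNOC.Cl
Why: Weinreb aminolysis with Me(Cl)Al–N(OMe)Me, formed from AlMe3 and the amine hydrochloride, converts the two aryl lactones (freeing O5–H and O7–H) and the two methyl esters into N-methoxy-N-methylamides; the reagent is Lewis-acidic and only weakly basic, so C3' is not epimerised.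

Step 12
Reactants: 18 tetrakis(N-methoxy-N-methylamide) 5,7-diol
Product: 19 tetrakis(N-methoxy-N-methylamide) 5,7-dibenzyl ether
Conditions: BnBr, K2CO3, DMF, 60 °C
Reagents that add atoms: benzyl bromide, BrCc1ccccc1
Why: Williamson etherification; ring A has no free carbon left for C-alkylation, and masking O5 and O7 keeps them from quenching the aryllithium in step 14 and from trapping the C2' oxocarbenium ion as a chroman ketal in step 16.

Step 13
Reactants: 20 4-bromoresorcinol
Product: 21 2,4-bis(benzyloxy)-1-bromobenzene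
Conditions: BnBr, K2CO3, DMF, 60 °C
Reagents that add atoms: benzyl bromide, BrCc1ccccc1
Why: Williamson etherification of both phenols.

Step 14
Reactants: 19 tetrakis(N-methoxy-N-methylamide) 5,7-dibenzyl ether; 21 2,4-bis(benzyloxy)-1-bromobenzene
Product: 23 tetraketone (each arm Ca(aryl)–C3'H(C(=O)Ar)–C4'H2–C(=O)Ar with Ar = 2,4-bis(benzyloxy)phenyl), via aryllithium 22 (not isolated)
Conditions: 21 (6 equiv), n-BuLi (6 equiv), THF, −78 °C; then 19, −78 to −20 °C; AcOH, −78 °C
Reagents that add atoms: 2,4-bis(benzyloxy)phenyllithium (compound 22), [Li]c1ccc(OCc2ccccc2)cc1OCc1ccccc1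
Why: Bromine–lithium exchange gives 22, which adds to each N-methoxy-N-methylamide to form a chelated tetrahedral adduct that collapses only on quench (Weinreb ketone synthesis), so each of the four carbonyl groups is arylated once and C3' is not touched. Four molecules of 22 are consumed per molecule of 19, one at each amide, which is why 21 and n-BuLi are used in excess.

Step 15
Reactants: 23 tetraketone; 24 4-(benzyloxy)benzaldehyde
Product: 27 bis(hemiketal) (each arm a 2'-aryl-2'-hydroxyoxolane with C3' (S) and C4' (S) and C5' (S); C2' as anomer mixture), via bis(Z-dibutylboron enolate) 25 (not isolated), via open-chain bis-aldol 26 (not isolated)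
Conditions: Bu2BOTf (2.4 equiv), iPr2NEt (3 equiv), CH2Cl2, −78 to 0 °C; 24 (3 equiv), −78 to −20 °C; H2O2, MeOH, pH 7 buffer, 0 °C
Reagents that add atoms: 4-(benzyloxy)benzaldehyde (compound 24), O=Cc1ccc(OCc2ccccc2)cc1
Why: Boron-mediated aldol reaction; soft enolisation should take only the ketone with an α-methylene group (C4') and give the Z-enolate 25, whose Zimmerman–Traxler chair leads to the syn C4'/C5' relationship (trans in the ring). Allylic 1,3-strain places C3'–H in the enolate plane, so the aldehyde should add to the face opposite the diarylmethyl group, which corresponds to (4'S,5'S). Each arm takes up one molecule of 24, two in all, and the C5' hydroxyl of 26 then closes onto the C2' ketone (5-exo-trig hemiketalisation), so that C4'–C5' and O1'–C2' are formed in both arms.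

Step 16
Reactants: 27 bis(hemiketal)
Product: 28 hexadeca-O-benzyl ether of the target (each oxolane 2'R,3'S,4'S,5'S)
Conditions: Et3SiH, BF3·OEt2, CH2Cl2, −78 °C; aq. NaHCO3
Reagents that add atoms: none
Why: Ionic hydrogenation of a hemiketal; BF3·OEt2 ionises C2'–OH to the aryl-stabilised cyclic oxocarbenium ion and the silane delivers hydride to the face away from the C3' diarylmethyl and C5' aryl groups, which leaves the C2' aryl group cis to them (2'R). The same sense is known from the reduction of 2-aryl lactols with 3,4-trans-4,5-trans substituents in tetrahydrofuran lignan chemistry, and the aryl ketones are not ionised at −78 °C. Any open-chain hydroxy ketone 26 in equilibrium with 27 reaches the same oxocarbenium ion by reductive etherification.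

Step 17
Reactants: 28 hexadeca-O-benzyl ether of the target
Product: 29 target compound CNP0225367.3
Conditions: H2 (1 atm), Pd(OH)2/C, THF/MeOH, rt
Reagents that add atoms: none
Why: Catalytic hydrogenolysis removes the sixteen benzyl groups under neutral conditions; the aryl ketones are conjugated with electron-rich rings and should resist reduction, and no stereocentre takes part.

## Compound list

1 | (+)-afzelechin, (2R,3S)-2-(4-hydroxyphenyl)chromane-3,5,7-triol | O[C@H]1Cc2c(O)cc(O)cc2O[C@@H]1c1ccc(O)cc1 | starting material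
2 | 5,7,O(B)-tri-O-benzylafzelechin (3-OH free) | O[C@H]1Cc2c(OCc3ccccc3)cc(OCc3ccccc3)cc2O[C@@H]1c1ccc(OCc2ccccc2)cc1 | intermediate
3 | 3,5,7,O(B)-tetra-O-benzylafzelechin | O(Cc1ccccc1)[C@H]1Cc2c(OCc3ccccc3)cc(OCc3ccccc3)cc2O[C@@H]1c1ccc(OCc2ccccc2)cc1 | intermediate
4 | 8-bromo-3,5,7,O(B)-tetra-O-benzylafzelechin | O(Cc1ccccc1)[C@H]1Cc2c(OCc3ccccc3)cc(OCc3ccccc3)c(Br)c2O[C@@H]1c1ccc(OCc2ccccc2)cc1 | intermediate
5 | 8-lithio-3,5,7,O(B)-tetra-O-benzylafzelechin | O(Cc1ccccc1)[C@H]1Cc2c(OCc3ccccc3)cc(OCc3ccccc3)c([Li])c2O[C@@H]1c1ccc(OCc2ccccc2)cc1 | intermediate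
6 | 3,5,7,O(B)-tetra-O-benzylafzelechin-8-carbaldehyde | O(Cc1ccccc1)[C@H]1Cc2c(OCc3ccccc3)cc(OCc3ccccc3)c(C=O)c2O[C@@H]1c1ccc(OCc2ccccc2)cc1 | intermediate
7 | 3,5,O(B)-tri-O-benzyl-7-hydroxyafzelechin-8-carbaldehyde | O(Cc1ccccc1)[C@H]1Cc2c(OCc3ccccc3)cc(O)c(C=O)c2O[C@@H]1c1ccc(OCc2ccccc2)cc1 | intermediate
8 | ethyl (E)-3-(3,5,O(B)-tri-O-benzyl-7-hydroxyafzelechin-8-yl)prop-2-enoate | O(Cc1ccccc1)[C@H]1Cc2c(OCc3ccccc3)cc(O)c(/C=C/C(=O)OCC)c2O[C@@H]1c1ccc(OCc2ccccc2)cc1 | intermediate
9 | mono-coumarin: 3,5,O(B)-tri-O-benzylafzelechin bridged O7–C(=O)–CH=CH–C8 | O(Cc1ccccc1)[C@H]1Cc2c(OCc3ccccc3)cc3OC(=O)C=Cc3c2O[C@@H]1c1ccc(OCc2ccccc2)cc1 | intermediate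
10 | 6-formyl mono-coumarin (9 with CHO at C6) | O(Cc1ccccc1)[C@H]1Cc2c(OCc3ccccc3)c(C=O)c3OC(=O)C=Cc3c2O[C@@H]1c1ccc(OCc2ccccc2)cc1 | intermediate
11 | 6-formyl-5-hydroxy mono-coumarin | O(Cc1ccccc1)[C@H]1Cc2c(O)c(C=O)c3OC(=O)C=Cc3c2O[C@@H]1c1ccc(OCc2ccccc2)cc1 | intermediate
12 | ethyl (E)-3-(5-hydroxy mono-coumarin-6-yl)prop-2-enoate | O(Cc1ccccc1)[C@H]1Cc2c(O)c(/C=C/C(=O)OCC)c3OC(=O)C=Cc3c2O[C@@H]1c1ccc(OCc2ccccc2)cc1 | intermediate
13 | afzelechin-fused bis-coumarin (O5–C(=O)–CH=CH–C6 and O7–C(=O)–CH=CH–C8; 3-O-benzyl, O(B)-benzyl; 2R,3S) | O(Cc1ccccc1)[C@H]1Cc2c3OC(=O)C=Cc3c3OC(=O)C=Cc3c2O[C@@H]1c1ccc(OCc2ccccc2)cc1 | intermediate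
14 | 4-(benzyloxy)phenylboronic acid | OB(O)c1ccc(OCc2ccccc2)cc1 | starting material
15 | bis(4-aryl-3,4-dihydrocoumarin), both Ca (S), aryl = 4-(benzyloxy)phenyl | O(Cc1ccccc1)[C@H]1Cc2c3OC(=O)C[C@@H](c5ccc(OCc6ccccc6)cc5)c3c3OC(=O)C[C@@H](c5ccc(OCc6ccccc6)cc5)c3c2O[C@@H]1c1ccc(OCc2ccccc2)cc1 | intermediate
16 | bis(lithium enolate) of 15 | O(Cc1ccccc1)[C@H]1Cc2c3OC(O[Li])=C[C@@H](c5ccc(OCc6ccccc6)cc5)c3c3OC(O[Li])=C[C@@H](c5ccc(OCc6ccccc6)cc5)c3c2O[C@@H]1c1ccc(OCc2ccccc2)cc1 | intermediate
17 | bis(3,4-trans-3-(2-methoxy-2-oxoethyl)-4-aryl-3,4-dihydrocoumarin) | O(Cc1ccccc1)[C@H]1Cc2c3OC(=O)[C@H](CC(=O)OC)[C@@H](c5ccc(OCc6ccccc6)cc5)c3c3OC(=O)[C@H](CC(=O)OC)[C@@H](c5ccc(OCc6ccccc6)cc5)c3c2O[C@@H]1c1ccc(OCc2ccccc2)cc1 | intermediate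
18 | tetrakis(N-methoxy-N-methylamide) 5,7-diol | O(Cc1ccccc1)[C@H]1Cc2c(O)c([C@H](c5ccc(OCc6ccccc6)cc5)[C@@H](CC(=O)N(C)OC)C(=O)N(C)OC)c(O)c([C@H](c5ccc(OCc6ccccc6)cc5)[C@@H](CC(=O)N(C)OC)C(=O)N(C)OC)c2O[C@@H]1c1ccc(OCc2ccccc2)cc1 | intermediate
19 | tetrakis(N-methoxy-N-methylamide) 5,7-dibenzyl ether | O(Cc1ccccc1)[C@H]1Cc2c(OCc3ccccc3)c([C@H](c5ccc(OCc6ccccc6)cc5)[C@@H](CC(=O)N(C)OC)C(=O)N(C)OC)c(OCc3ccccc3)c([C@H](c5ccc(OCc6ccccc6)cc5)[C@@H](CC(=O)N(C)OC)C(=O)N(C)OC)c2O[C@@H]1c1ccc(OCc2ccccc2)cc1 | intermediate
20 | 4-bromoresorcinol | Oc1ccc(Br)c(O)c1 | starting material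
21 | 2,4-bis(benzyloxy)-1-bromobenzene | Brc1ccc(OCc2ccccc2)cc1OCc1ccccc1 | intermediate
22 | 2,4-bis(benzyloxy)phenyllithium | [Li]c1ccc(OCc2ccccc2)cc1OCc1ccccc1 | intermediate
23 | tetraketone, bis(1,4-diketone) with four 2,4-bis(benzyloxy)phenyl ketones | O(Cc1ccccc1)[C@H]1Cc2c(OCc3ccccc3)c([C@H](c5ccc(OCc6ccccc6)cc5)[C@@H](CC(=O)c5ccc(OCc6ccccc6)cc5OCc5ccccc5)C(=O)c5ccc(OCc6ccccc6)cc5OCc5ccccc5)c(OCc3ccccc3)c([C@H](c5ccc(OCc6ccccc6)cc5)[C@@H](CC(=O)c5ccc(OCc6ccccc6)cc5OCc5ccccc5)C(=O)c5ccc(OCc6ccccc6)cc5OCc5ccccc5)c2O[C@@H]1c1ccc(OCc2ccccc2)cc1 | intermediate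
24 | 4-(benzyloxy)benzaldehyde | O=Cc1ccc(OCc2ccccc2)cc1 | starting material
25 | bis(Z-dibutylboron enolate) of 23 at C4' | O(Cc1ccccc1)[C@H]1Cc2c(OCc3ccccc3)c([C@H](c5ccc(OCc6ccccc6)cc5)[C@@H](/C=C(\OB(CCCC)CCCC)c5ccc(OCc6ccccc6)cc5OCc5ccccc5)C(=O)c5ccc(OCc6ccccc6)cc5OCc5ccccc5)c(OCc3ccccc3)c([C@H](c5ccc(OCc6ccccc6)cc5)[C@@H](/C=C(\OB(CCCC)CCCC)c5ccc(OCc6ccccc6)cc5OCc5ccccc5)C(=O)c5ccc(OCc6ccccc6)cc5OCc5ccccc5)c2O[C@@H]1c1ccc(OCc2ccccc2)cc1 | intermediate
26 | open-chain bis-aldol (C3' S, C4' S, C5' S in each arm) | O(Cc1ccccc1)[C@H]1Cc2c(OCc3ccccc3)c([C@H](c5ccc(OCc6ccccc6)cc5)[C@@H]([C@H](C(=O)c5ccc(OCc6ccccc6)cc5OCc5ccccc5)[C@H](O)c5ccc(OCc6ccccc6)cc5)C(=O)c5ccc(OCc6ccccc6)cc5OCc5ccccc5)c(OCc3ccccc3)c([C@H](c5ccc(OCc6ccccc6)cc5)[C@@H]([C@H](C(=O)c5ccc(OCc6ccccc6)cc5OCc5ccccc5)[C@H](O)c5ccc(OCc6ccccc6)cc5)C(=O)c5ccc(OCc6ccccc6)cc5OCc5ccccc5)c2O[C@@H]1c1ccc(OCc2ccccc2)cc1 | intermediate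
27 | bis(hemiketal), two 2'-aryl-2'-hydroxyoxolanes (C2' anomer mixture) | O(Cc1ccccc1)[C@H]1Cc2c(OCc3ccccc3)c([C@H](c5ccc(OCc6ccccc6)cc5)[C@H]3[C@H](C(=O)c5ccc(OCc6ccccc6)cc5OCc5ccccc5)[C@@H](c5ccc(OCc6ccccc6)cc5)OC3(O)c5ccc(OCc6ccccc6)cc5OCc5ccccc5)c(OCc3ccccc3)c([C@H](c5ccc(OCc6ccccc6)cc5)[C@H]3[C@H](C(=O)c5ccc(OCc6ccccc6)cc5OCc5ccccc5)[C@@H](c5ccc(OCc6ccccc6)cc5)OC3(O)c5ccc(OCc6ccccc6)cc5OCc5ccccc5)c2O[C@@H]1c1ccc(OCc2ccccc2)cc1 | intermediate
28 | hexadeca-O-benzyl ether of the target | O(Cc1ccccc1)[C@H]1Cc2c(OCc3ccccc3)c([C@H](c5ccc(OCc6ccccc6)cc5)[C@H]3[C@H](C(=O)c5ccc(OCc6ccccc6)cc5OCc5ccccc5)[C@@H](c5ccc(OCc6ccccc6)cc5)O[C@H]3c5ccc(OCc6ccccc6)cc5OCc5ccccc5)c(OCc3ccccc3)c([C@H](c5ccc(OCc6ccccc6)cc5)[C@H]3[C@H](C(=O)c5ccc(OCc6ccccc6)cc5OCc5ccccc5)[C@@H](c5ccc(OCc6ccccc6)cc5)O[C@H]3c5ccc(OCc6ccccc6)cc5OCc5ccccc5)c2O[C@@H]1c1ccc(OCc2ccccc2)cc1 | intermediate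
29 | CNP0225367.3 | O=C(c1ccc(O)cc1O)[C@H]1[C@H]([C@@H](c2ccc(O)cc2)c2c(O)c3c(c([C@H](c4ccc(O)cc4)[C@H]4[C@H](C(=O)c5ccc(O)cc5O)[C@@H](c5ccc(O)cc5)O[C@H]4c4ccc(O)cc4O)c2O)O[C@H](c2ccc(O)cc2)[C@@H](O)C3)[C@H](c2ccc(O)cc2O)O[C@@H]1c1ccc(O)cc1 | target

## Step count and least certain steps

Total step count: 17. Longest linear sequence: 16 steps (steps 1 to 12 and 14 to 17, from 1 to 29); step 13 is a one-step side branch.

Step 9 (key step). The most likely failure is slow insertion at the two β-carbons, each of which has an oxygen-bearing peri neighbour, so that protodeboronation of 14 outruns the addition and the reaction stops after one arylation. Forcing it with heat would cost enantioface selectivity. The fallback separates bond formation from stereocontrol. It sets out from 13: arylation with 14 under Pd(OAc)2 and 1,10-phenanthroline with O2 as oxidant (oxidative Heck-type coupling at the coumarin β-carbon, divalent palladium) gives the bis(4-arylcoumarin) F1, which has no stereocentre at Ca. Asymmetric conjugate reduction of F1 with a hydride of monovalent copper made from Cu(OAc)2, one enantiomer of DTBM-SEGPHOS and a hydrosilane then delivers hydrogen, not the aryl group, to Ca under ligand control and comes back to the route at 15.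

Step 14. Four additions have to go to completion in one flask. The C2' amides are flanked by C3' with its diarylmethyl group, and 22 carries an ortho substituent. Deprotonation next to the amide, or base-induced loss of the N-methoxy group, may therefore compete with addition, leaving the fourfold arylation incomplete and scrambling C3'. The fallback sets out from 19 and uses aldehydes, which are smaller and more electrophilic. Reduction with (i-Bu)2AlH at −78 °C gives the tetra-aldehyde F2. Addition of 22 in the presence of CeCl3, which keeps the nucleophile from acting as a base, gives the tetrol F3 as a mixture of carbinol epimers. Oxidation with Dess–Martin periodinane removes those centres and comes back at 23.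

Step 15. Two processes threaten this step. The 1,4-diketone may not survive enolisation cleanly (enolisation towards C3' erodes the centre set in step 10, and the Lewis-acidic boron triflate can close a 1,4-diketone to a furan). The facial bias from C3' also has to be expressed in both arms, so a modest preference is squared. The fallback moves the aldol to a stage where no ketone exists. It sets out from 19: LiN(iPr)2 at −78 °C should remove a proton from the unhindered C4' methylene of each arm, 24 is added, and the aldolates are silylated in the same flask with tert-butyldimethylsilyl triflate to give the bis-silyl ether F4. Addition of 22 as in step 14 gives the tetraketone bis-silyl ether F5 (the same compound as A1), and HF·pyridine frees the C5' hydroxyl groups, which close to the hemiketals and come back at 27.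

Step 16. BF3·OEt2 may also ionise the benzylic C2'–O and C5'–O bonds of the product, or the C5' carbinol of any open-chain material, because the alkoxyphenyl groups stabilise the cations strongly. That would lead to ring opening, over-reduction or equilibration of the cis C2' centre. The fallback replaces the ionic reduction by a radical one under neutral conditions. It sets out from 27: thiophenol with pyridinium p-toluenesulfonate gives the bis(O,S-ketal) F6, and Bu3SnH with azobisisobutyronitrile in toluene at 80 °C generates the C2' radical, which should take hydrogen from the same, less hindered face and come back at 28.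

Step 17. The long exposure needed to remove sixteen benzyl groups may carry hydrogenolysis beyond O-debenzylation, into the benzylic C–O bonds of the oxolanes and of C2–O1 or into the aryl ketones. The fallback is non-reductive: from 28, BCl3 with pentamethylbenzene as cation scavenger in CH2Cl2 at −78 °C cleaves the benzyl ethers by a Lewis-acid mechanism and gives 29 directly.

## Further compounds

F1 | step 9 | bis(4-arylcoumarin), 13 with a 4-(benzyloxy)phenyl group on each Ca | O(Cc1ccccc1)[C@H]1Cc2c3OC(=O)C=C(c5ccc(OCc6ccccc6)cc5)c3c3OC(=O)C=C(c5ccc(OCc6ccccc6)cc5)c3c2O[C@@H]1c1ccc(OCc2ccccc2)cc1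
F2 | step 14 | tetra-aldehyde, 19 with each amide reduced to CHO | O(Cc1ccccc1)[C@H]1Cc2c(OCc3ccccc3)c([C@H](c5ccc(OCc6ccccc6)cc5)[C@@H](CC=O)C=O)c(OCc3ccccc3)c([C@H](c5ccc(OCc6ccccc6)cc5)[C@@H](CC=O)C=O)c2O[C@@H]1c1ccc(OCc2ccccc2)cc1
F3 | step 14 | tetrol, four 2,4-bis(benzyloxy)phenyl carbinols (carbinol epimers) | O(Cc1ccccc1)[C@H]1Cc2c(OCc3ccccc3)c([C@H](c5ccc(OCc6ccccc6)cc5)[C@@H](CC(O)c5ccc(OCc6ccccc6)cc5OCc5ccccc5)C(O)c5ccc(OCc6ccccc6)cc5OCc5ccccc5)c(OCc3ccccc3)c([C@H](c5ccc(OCc6ccccc6)cc5)[C@@H](CC(O)c5ccc(OCc6ccccc6)cc5OCc5ccccc5)C(O)c5ccc(OCc6ccccc6)cc5OCc5ccccc5)c2O[C@@H]1c1ccc(OCc2ccccc2)cc1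
F4 | step 15 | bis-aldol of 19 at C4' as bis(tert-butyldimethylsilyl) ether | O(Cc1ccccc1)[C@H]1Cc2c(OCc3ccccc3)c([C@H](c5ccc(OCc6ccccc6)cc5)[C@@H]([C@H](C(=O)N(C)OC)[C@H](O[Si](C)(C)C(C)(C)C)c5ccc(OCc6ccccc6)cc5)C(=O)N(C)OC)c(OCc3ccccc3)c([C@H](c5ccc(OCc6ccccc6)cc5)[C@@H]([C@H](C(=O)N(C)OC)[C@H](O[Si](C)(C)C(C)(C)C)c5ccc(OCc6ccccc6)cc5)C(=O)N(C)OC)c2O[C@@H]1c1ccc(OCc2ccccc2)cc1
F5 | step 15 | bis(tert-butyldimethylsilyl) ether of 26 | O(Cc1ccccc1)[C@H]1Cc2c(OCc3ccccc3)c([C@H](c5ccc(OCc6ccccc6)cc5)[C@@H]([C@H](C(=O)c5ccc(OCc6ccccc6)cc5OCc5ccccc5)[C@H](O[Si](C)(C)C(C)(C)C)c5ccc(OCc6ccccc6)cc5)C(=O)c5ccc(OCc6ccccc6)cc5OCc5ccccc5)c(OCc3ccccc3)c([C@H](c5ccc(OCc6ccccc6)cc5)[C@@H]([C@H](C(=O)c5ccc(OCc6ccccc6)cc5OCc5ccccc5)[C@H](O[Si](C)(C)C(C)(C)C)c5ccc(OCc6ccccc6)cc5)C(=O)c5ccc(OCc6ccccc6)cc5OCc5ccccc5)c2O[C@@H]1c1ccc(OCc2ccccc2)cc1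
F6 | step 16 | bis(O,S-ketal), 27 with SPh in place of each C2' hydroxyl (C2' epimers) | O(Cc1ccccc1)[C@H]1Cc2c(OCc3ccccc3)c([C@H](c5ccc(OCc6ccccc6)cc5)[C@H]3[C@H](C(=O)c5ccc(OCc6ccccc6)cc5OCc5ccccc5)[C@@H](c5ccc(OCc6ccccc6)cc5)OC3(Sc4ccccc4)c5ccc(OCc6ccccc6)cc5OCc5ccccc5)c(OCc3ccccc3)c([C@H](c5ccc(OCc6ccccc6)cc5)[C@H]3[C@H](C(=O)c5ccc(OCc6ccccc6)cc5OCc5ccccc5)[C@@H](c5ccc(OCc6ccccc6)cc5)OC3(Sc4ccccc4)c5ccc(OCc6ccccc6)cc5OCc5ccccc5)c2O[C@@H]1c1ccc(OCc2ccccc2)cc1
F0 | step 17 | none | none
A1 | alternative 1 | bis(1,4-diketone) with silylated C5' carbinols | c9ccccc9CO[C@H]1Cc2c(OCc9ccccc9)c([C@H](c7ccc(OCc9ccccc9)cc7)[C@H](C(=O)c8ccc(OCc9ccccc9)cc8OCc9ccccc9)[C@H](C(=O)c8ccc(OCc9ccccc9)cc8OCc9ccccc9)[C@@H](c7ccc(OCc9ccccc9)cc7)O[Si](C)(C)C(C)(C)C)c(OCc9ccccc9)c([C@H](c7ccc(OCc9ccccc9)cc7)[C@H](C(=O)c8ccc(OCc9ccccc9)cc8OCc9ccccc9)[C@H](C(=O)c8ccc(OCc9ccccc9)cc8OCc9ccccc9)[C@@H](c7ccc(OCc9ccccc9)cc7)O[Si](C)(C)C(C)(C)C)c2O[C@@H]1c7ccc(OCc9ccccc9)cc7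
A2 | alternative 2 | bis(tetrahydrofuro[2,3-b]chromene ketal) with the full carbon skeleton | c9ccccc9CO[C@H]1Cc2c3O[C@]5(c8ccc(OCc9ccccc9)cc8OCc9ccccc9)O[C@H](c7ccc(OCc9ccccc9)cc7)[C@@H](C(=O)c8ccc(OCc9ccccc9)cc8OCc9ccccc9)[C@@H]5[C@@H](c7ccc(OCc9ccccc9)cc7)c3c4O[C@]5(c8ccc(OCc9ccccc9)cc8OCc9ccccc9)O[C@H](c7ccc(OCc9ccccc9)cc7)[C@@H](C(=O)c8ccc(OCc9ccccc9)cc8OCc9ccccc9)[C@@H]5[C@@H](c7ccc(OCc9ccccc9)cc7)c4c2O[C@@H]1c7ccc(OCc9ccccc9)cc7
A3 | alternative 3 | perbenzyl ether of the target (identical with 28) | c9ccccc9CO[C@H]1Cc2c(OCc9ccccc9)c([C@H](c7ccc(OCc9ccccc9)cc7)[C@H]4[C@H](C(=O)c8ccc(OCc9ccccc9)cc8OCc9ccccc9)[C@@H](c7ccc(OCc9ccccc9)cc7)O[C@H]4c8ccc(OCc9ccccc9)cc8OCc9ccccc9)c(OCc9ccccc9)c([C@H](c7ccc(OCc9ccccc9)cc7)[C@H]4[C@H](C(=O)c8ccc(OCc9ccccc9)cc8OCc9ccccc9)[C@@H](c7ccc(OCc9ccccc9)cc7)O[C@H]4c8ccc(OCc9ccccc9)cc8OCc9ccccc9)c2O[C@@H]1c7ccc(OCc9ccccc9)cc7
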